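The ratio that opened this for me was 3.52: in the autumn run, where starting material and second substrate were charged with a precatalyst to make target, twice the time gave that many times the target as read, more than 2 and near 4.

the same everywhere: starting material 0.020 M; precatalyst 0.01 mol%
- autumn: second substrate 4 equiv; temperature 40 °C; run made earlier
- Sunday's: second substrate 2.00 equiv; temperature 40 °C; time 4.0 min
- Friday's: second substrate 2.00 equiv; temperature −10 °C; time 4.0 min
- Saturday's: second substrate 2.00 equiv; temperature 15 °C; time 4.0 min

autumn run (percent of the starting material charged)

| time / s | target / % |
|---|---|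
| 12.0 | 0 |
| 25.0 | 3.3 |
| 40.0 | 8.0 |
| 50.0 | 11.6 |

(standard deviation of a reading: 0.5 percentage points)

- which flask leads in amount of target, in percent of the starting material charged ("all alike" within 1.5 percentage points) (Sunday's / Friday's / Saturday's / all alike)
- how much target is there at the end, in percent of the starting material charged: Sunday's
- how much target is there at the end, in percent of the starting material charged: Friday's
- how much target is there at the end, in percent of the starting material charged: Saturday's

- the earlier runs do not show what temperature does; that part of a forecast is a guess

A fixed amount of catalyst at low conversion gives a ratio near 2. Catalyst appearing steadily gives a rate that grows with time, and so target that grows with the square of time. I therefore worked with the fraction of starting material left, f, taken as 1 minus the fraction of target read, and not with the fraction made. I defined the wake time τ as the time at which −ln f reaches 1, so that τ = t/√(−ln f) and −ln f follows the square of t/τ.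

Read down the table, the row at 25.0 s gives 136 s, the row at 40.0 s gives 139 s, and the row at 50.0 s gives 142 s. These stand level within the scatter, so I carried the last as a reading. The row at 12.0 s fits too: τ allows 0.712 % there, against 0 % read with a scatter of 0.5 percentage points.

Sunday's has half the second substrate of the autumn run. I assumed it enters both the waking and the turnover, which lengthens τ by the ratio of the charges to 285 s. Over 4.0 min that leaves 49.2 % of the starting material, so my own figure for target in Sunday's is 50.8 %. The readings say nothing of temperature, so for Friday's at −10 °C and Saturday's at 15 °C I guessed a longer τ, with Sunday's leading.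

The forecast named Sunday's, with 45 % for Sunday's, 0.2 % for Friday's and 4 % for Saturday's, and said: “Temperature is a guess”.

The flasks gave Sunday's in the lead, with 46.9 % for Sunday's, 0.0577 % for Friday's and 3.97 % for Saturday's.

    free enzyme → unfolded enzyme (k = 7.21 × 10⁻⁵ s⁻¹, Ea = 196 kJ mol⁻¹)
    starting material + free enzyme ⇌ starting complex (K = 18.0 L mol⁻¹, k = 2.54 × 10⁶ L mol⁻¹ s⁻¹, Ea = 13.0 kJ mol⁻¹, ΔH = −34.0 kJ mol⁻¹)
    second substrate + starting complex ⇌ ternary complex (K = 69.0 L mol⁻¹, k = 1.15 × 10⁶ L mol⁻¹ s⁻¹, Ea = 17.0 kJ mol⁻¹, ΔH = −7.00 kJ mol⁻¹)
    ternary complex → free enzyme + target (k = 154 s⁻¹, Ea = 59.0 kJ mol⁻¹)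
    target → over-reaction product (k = 0.00182 s⁻¹, Ea = 94.0 kJ mol⁻¹)
    second substrate + precatalyst → free enzyme + spent reagent (k = 0.171 L mol⁻¹ s⁻¹, Ea = 55.0 kJ mol⁻¹)
    (constants at 40 °C)

In Friday's the half-life of the precatalyst by its waking step, 94 min, was far longer than the 4.0 min of the run, and 97.1 % of the precatalyst still stood at the end. Friday's target reads as τ = 166 min, and Sunday's 44 % of starting material left reads as 265 s, against my 285 s. A neighbour of Friday's with 0.04 mol% of precatalyst, 4.00 times the loading, takes half of Friday's τ if target follows the loading, which gives 0.232 %, and that flask stood at 0.231 % of target.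

All runs come from a simulation for substances that don't exist; noise was put on by code.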